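The route rests on the C9–C10 σ-bond next to the E-trisubstituted C1=C10 olefin of the ten-membered carbocycle. This ring is not closed directly. It forms by contraction of an eleven-membered boracycle, a cyclic alkenyl boronate complex in which boron bridges C9 and C10 and the olefin still has the unstrained Z geometry. Iodine triggers a 1,2-metallate shift of C9 from boron to C10. Anti elimination of boron and iodide then delivers the strained E olefin stereospecifically. The boracycle is generated from an acyclic (Z)-vinyl iodide with a terminal pinacol boronate that already carries the epoxide and all five stereocentres.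

Key step: step 13

Numbering: the germacrane numbering of the target is used for all intermediates. The ring is C1–C10, with the C1=C10 olefin (methyl C14 on C10), C3 (angelate), the C4 (methyl C15)–C5 epoxide, C6 (acetate) and C7 (isopropyl).
Assumption 1: (S)-TRIP is taken to send an allyl boronate to the Si face of an aldehyde, because the (R)-acid attacks the Re face in this reaction type. The antipodal acid is equally available.
Assumption 2: compounds 1, 2, 8 and 23 are taken as commercial.

Step 1
Reactants: 1 methyl acetate; 2 (E)-4-acetoxy-2-methylbut-2-enal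
Product: 3 rac-methyl (4E)-6-acetoxy-3-hydroxy-4-methylhex-4-enoate
Conditions: LDA (1.05 equiv), THF, −78 °C; then 2; AcOH quench at −78 °C
Reagents that add atoms: none
Why: Lithium enolate aldol addition, in which 1,2-attack on the enal at −78 °C is far faster than attack on the primary acetate; C3 is formed racemic and is resolved in step 2.

Step 2
Reactants: 3 rac-methyl (4E)-6-acetoxy-3-hydroxy-4-methylhex-4-enoate
Product: 4 methyl (3S,4E)-6-acetoxy-3-hydroxy-4-methylhex-4-enoate
Conditions: Ti(OiPr)4 (10 mol %), D-(−)-DIPT (15 mol %), TBHP (0.6 equiv), 4 Å MS, CH2Cl2, −20 °C, run past half conversion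
Reagents that add atoms: none
Why: Sharpless kinetic resolution, in which D-(−)-tartrate epoxidises the (3R)-allylic alcohol much faster (to the erythro epoxy alcohol, removed by chromatography), so the (3S)-alcohol should remain in high enantiomeric purity.

Step 3
Reactants: 4 methyl (3S,4E)-6-acetoxy-3-hydroxy-4-methylhex-4-enoate
Product: 5 methyl (3S,4E)-6-acetoxy-3-(tert-butyldimethylsilyloxy)-4-methylhex-4-enoate
Conditions: TBSCl, imidazole, DMF, rt
Reagents that add atoms: tert-butyldimethylsilyl chloride, CC(C)(C)[Si](C)(C)Cl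
Why: Standard silylation of the only free hydroxyl group; C3 is not touched.

Step 4
Reactants: 5 methyl (3S,4E)-6-acetoxy-3-(tert-butyldimethylsilyloxy)-4-methylhex-4-enoate
Product: 6 methyl (3S,4E)-3-(tert-butyldimethylsilyloxy)-6-hydroxy-4-methylhex-4-enoate
Conditions: K2CO3 (0.2 equiv), MeOH, 0 °C
Reagents that add atoms: none
Why: Zemplén-type transesterification removes the primary allylic acetate, while exchange at the methyl ester is degenerate in methanol.

Step 5
Reactants: 6 methyl (3S,4E)-3-(tert-butyldimethylsilyloxy)-6-hydroxy-4-methylhex-4-enoate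
Product: 7 methyl (3S,4E)-3-(tert-butyldimethylsilyloxy)-4-methyl-6-oxohex-4-enoate
Conditions: MnO2, CH2Cl2, rt
Reagents that add atoms: none
Why: MnO2 oxidation is selective for the allylic alcohol and keeps the E geometry of the new enal.

Step 6
Reactants: 8 4-methylpent-1-en-3-ol (racemic)
Product: 9 (E)-2-(4-methylpent-2-en-1-yl)-4,4,5,5-tetramethyl-1,3,2-dioxaborolane
Conditions: B2pin2, Pd(MeCN)4(BF4)2 (5 mol %), DMSO/MeOH, rt to 40 °C
Reagents that add atoms: bis(pinacolato)diboron, CC1(C)OB(OC1(C)C)B1OC(C)(C)C(C)(C)O1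
Why: Pd-catalysed borylation of an allylic alcohol through an η3-allyl complex places boron at the unhindered terminus and should give the linear E allyl boronate.

Step 7
Reactants: 7 methyl (3S,4E)-3-(tert-butyldimethylsilyloxy)-4-methyl-6-oxohex-4-enoate; 9 (E)-2-(4-methylpent-2-en-1-yl)-4,4,5,5-tetramethyl-1,3,2-dioxaborolane
Product: 10 methyl (3S,4E,6S,7S)-3-(tert-butyldimethylsilyloxy)-6-hydroxy-4-methyl-7-(propan-2-yl)nona-4,8-dienoate (6,7-anti)
Conditions: (S)-TRIP (5 mol %), 4 Å MS, toluene, −30 °C; aqueous work-up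
Reagents that add atoms: none
Why: Chiral phosphoric acid-catalysed type I allylboration through a closed chair transition state, in which the E boronate sets the 6,7-anti relation and the catalyst selects the Si face of the enal (6S).

Step 8
Reactants: 10 methyl (3S,4E,6S,7S)-3-(tert-butyldimethylsilyloxy)-6-hydroxy-4-methyl-7-(propan-2-yl)nona-4,8-dienoate
Product: 11 methyl (3S,6S,7S)-3-(tert-butyldimethylsilyloxy)-4,5-epoxy-6-hydroxy-4-methyl-7-(propan-2-yl)non-8-enoate (trans-epoxide, oxygen threo to O6, C4 and C5 as in 25)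
Conditions: mCPBA, NaHCO3, CH2Cl2, 0 °C
Reagents that add atoms: 3-chloroperbenzoic acid, OOC(=O)c1cccc(Cl)c1
Why: Hydroxyl-directed Prilezhaev (Henbest) epoxidation, in which A1,3 strain with the C15 methyl (cis to C6) holds H6 in the olefin plane so the peracid is delivered from the OH face to give the threo epoxy alcohol, and the trisubstituted olefin reacts well before the vinyl group.

Step 9
Reactants: 11 methyl (3S,6S,7S)-3-(tert-butyldimethylsilyloxy)-4,5-epoxy-6-hydroxy-4-methyl-7-(propan-2-yl)non-8-enoate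
Product: 12 the 6-O-triethylsilyl ether of 11
Conditions: TESCl, imidazole, DMAP (cat.), CH2Cl2, 0 °C to rt
Reagents that add atoms: triethylsilyl chloride, CC[Si](Cl)(CC)CC
Why: Silylation under non-basic conditions avoids Payne migration and gives a C6 ether that can later be removed in the presence of the C3 TBS ether.

Step 10
Reactants: 12 the 6-O-triethylsilyl ether of 11
Product: 13 methyl 3-(TBS-oxy)-4,5-epoxy-4-methyl-7-(propan-2-yl)-9-(pinacolboryl)-6-(TES-oxy)nonanoate (C3–C7 as in 25)
Conditions: HBpin (1.2 equiv), [Ir(cod)Cl]2 (1.5 mol %), dppe (3 mol %), CH2Cl2, rt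
Reagents that add atoms: pinacolborane, [H]B1OC(C)(C)C(C)(C)O1
Why: Iridium-catalysed anti-Markovnikov hydroboration of the only olefin places boron on terminal C9 and tolerates ester, epoxide and silyl ethers.

Step 11
Reactants: 13 methyl 3-(TBS-oxy)-4,5-epoxy-4-methyl-7-(propan-2-yl)-9-(pinacolboryl)-6-(TES-oxy)nonanoate
Product: 14 3-(TBS-oxy)-4,5-epoxy-4-methyl-7-(propan-2-yl)-9-(pinacolboryl)-6-(TES-oxy)nonanal
Conditions: DIBAL-H (1.1 equiv), CH2Cl2, −78 °C; Rochelle salt work-up
Reagents that add atoms: none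
Why: Partial ester reduction stops at the tetrahedral aluminate at −78 °C and frees the C1 aldehyde on work-up; the alkyl boronate and the epoxide are inert at this temperature.

Step 12
Reactants: 14 3-(TBS-oxy)-4,5-epoxy-4-methyl-7-(propan-2-yl)-9-(pinacolboryl)-6-(TES-oxy)nonanal
Product: 15 the (Z)-vinyl iodide C14H3–C10(I)=C1H–C2 (iodine cis to C2) that carries the C3–C9 chain of 14 with its C9 pinacol boronate
Conditions: EtPPh3I, n-BuLi, THF; I2, −78 °C; NaHMDS, −20 °C; then 14, −78 °C
Reagents that add atoms: ethyltriphenylphosphonium iodide, CC[P+](c1ccccc1)(c1ccccc1)c1ccccc1.[I-]; iodine, II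
Why: Stork–Zhao olefination, in which the non-stabilised α-iodo ylide reacts under kinetic control through the cis-oxaphosphetane and should put iodine cis to C2.

Step 13
Reactants: 15 the (Z)-vinyl iodide with C9 pinacol boronate
Product: 19 (1(10)E)-3-(TBS-oxy)-6-(TES-oxy)-4,5-epoxygermacr-1(10)-ene (C3–C7 as in 25), via alkenyllithium 16 (not isolated), via cyclic lithium boronate 17 (not isolated), via iodo boronic ester 18 (not isolated)
Conditions: t-BuLi (2.05 equiv), THF/Et2O, 1 mM, −78 to −40 °C; I2 (1.2 equiv), THF, −78 °C; NaOMe, MeOH, −78 °C to rt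
Reagents that add atoms: none
Why: Proposed new method: iodine–lithium exchange, faster than addition of t-BuLi to the boronic ester, gives the configurationally stable (Z)-alkenyllithium 16, which at 1 mM attacks its own C9 boronic ester and closes the eleven-membered boracycle 17 by C10–B bond formation (attack on trigonal boron, olefin cis within the ring). Iodine adds to the electron-rich alkenyl boronate, and C9, the only carbon ligand able to migrate, shifts from boron to C10 anti to the iodonium (three-centre 1,2-metallate rearrangement), which contracts the ring to the ten-membered carbocycle 18 and moves boron to an exocyclic position. Methoxide then induces anti-periplanar loss of boron and iodide, so the two stereospecific anti events invert the olefin, and iodine cis to C2 in 15 becomes C9 trans to C2, the E geometry of the target. The closest known reaction type is the Zweifel olefination, whose intramolecular variant has been shown only for small boracycles with no olefin geometry at stake, and its extension to a medium ring is the new element. The transient centres C1 and C10 of 18 are fixed relative to each other by the anti addition whichever olefin face reacts, and C3–C7 are untouched. The step needs ring closure to beat oligomerisation, which high dilution, fast and irreversible B–C bond formation and the two rigid units in the tether (trans-epoxide, cis-olefin) are meant to secure.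

Step 14
Reactants: 19 (1(10)E)-3-(TBS-oxy)-6-(TES-oxy)-4,5-epoxygermacr-1(10)-ene
Product: 20 (1(10)E)-3-(TBS-oxy)-4,5-epoxygermacr-1(10)-en-6-ol
Conditions: HF·pyridine, excess pyridine, THF, 0 °C
Reagents that add atoms: none
Why: Selective desilylation, in which the TES ether is cleaved much faster than the TBS ether, and the pyridine buffer protects the acid-labile 4,5-epoxy-1(10)-ene from transannular cyclisation.

Step 15
Reactants: 20 (1(10)E)-3-(TBS-oxy)-4,5-epoxygermacr-1(10)-en-6-ol
Product: 21 (1(10)E)-6-acetoxy-3-(TBS-oxy)-4,5-epoxygermacr-1(10)-ene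
Conditions: Ac2O, Et3N, DMAP (cat.), CH2Cl2, rt
Reagents that add atoms: acetic anhydride, CC(=O)OC(C)=O
Why: DMAP-catalysed acetylation of the only free hydroxyl group proceeds with retention at C6.

Step 16
Reactants: 21 (1(10)E)-6-acetoxy-3-(TBS-oxy)-4,5-epoxygermacr-1(10)-ene
Product: 22 (1(10)E)-6-acetoxy-4,5-epoxygermacr-1(10)-en-3-ol
Conditions: TBAF/AcOH (1:1), THF, rt
Reagents that add atoms: none
Why: Buffered fluoride desilylation frees O3, and the acetate cannot migrate across the trans-epoxide and survives the near-neutral medium.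

Step 17
Reactants: 22 (1(10)E)-6-acetoxy-4,5-epoxygermacr-1(10)-en-3-ol; 23 angelic acid
Product: 25 CNP0180504.1 (3-angeloyloxy-6-acetoxy-4,5-epoxygermacr-1(10)E-ene), via angelic trichlorobenzoic mixed anhydride 24 (not isolated)
Conditions: 23, 2,4,6-trichlorobenzoyl chloride, Et3N, toluene, rt; then 22, 80 °C (no DMAP)
Reagents that add atoms: none
Why: Yamaguchi-type mixed-anhydride esterification without a nucleophilic catalyst is the usual way to acylate with angelic acid while keeping the Z olefin, and C3 keeps its configuration because only the O–H bond reacts.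

Compound list
1 | methyl acetate | COC(C)=O | starting material
2 | (E)-4-acetoxy-2-methylbut-2-enal | O=C/C(C)=C/COC(C)=O | starting material
3 | rac-methyl (4E)-6-acetoxy-3-hydroxy-4-methylhex-4-enoate | COC(=O)CC(O)/C(C)=C/COC(C)=O | intermediate
4 | methyl (3S,4E)-6-acetoxy-3-hydroxy-4-methylhex-4-enoate | COC(=O)C[C@H](O)/C(C)=C/COC(C)=O | intermediate
5 | methyl (3S,4E)-6-acetoxy-3-(TBS-oxy)-4-methylhex-4-enoate | COC(=O)C[C@H](O[Si](C)(C)C(C)(C)C)/C(C)=C/COC(C)=O | intermediate
6 | methyl (3S,4E)-3-(TBS-oxy)-6-hydroxy-4-methylhex-4-enoate | COC(=O)C[C@H](O[Si](C)(C)C(C)(C)C)/C(C)=C/CO | intermediate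
7 | methyl (3S,4E)-3-(TBS-oxy)-4-methyl-6-oxohex-4-enoate | COC(=O)C[C@H](O[Si](C)(C)C(C)(C)C)/C(C)=C/C=O | intermediate
8 | 4-methylpent-1-en-3-ol (racemic) | C=CC(O)C(C)C | starting material
9 | (E)-2-(4-methylpent-2-en-1-yl)-4,4,5,5-tetramethyl-1,3,2-dioxaborolane | CC(C)/C=C/CB1OC(C)(C)C(C)(C)O1 | intermediate
10 | methyl (3S,4E,6S,7S)-3-(TBS-oxy)-6-hydroxy-4-methyl-7-isopropylnona-4,8-dienoate | COC(=O)C[C@H](O[Si](C)(C)C(C)(C)C)/C(C)=C/[C@@H](O)[C@@H](C(C)C)C=C | intermediate
11 | methyl 3-(TBS-oxy)-4,5-epoxy-6-hydroxy-4-methyl-7-isopropylnon-8-enoate (threo epoxy alcohol) | COC(=O)C[C@H](O[Si](C)(C)C(C)(C)C)[C@@]1(C)O[C@@H]1[C@@H](O)[C@@H](C(C)C)C=C | intermediate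
12 | 6-O-TES ether of 11 | COC(=O)C[C@H](O[Si](C)(C)C(C)(C)C)[C@@]1(C)O[C@@H]1[C@@H](O[Si](CC)(CC)CC)[C@@H](C(C)C)C=C | intermediate
13 | C9 pinacol boronate methyl ester | COC(=O)C[C@H](O[Si](C)(C)C(C)(C)C)[C@@]1(C)O[C@@H]1[C@@H](O[Si](CC)(CC)CC)[C@@H](C(C)C)CCB2OC(C)(C)C(C)(C)O2 | intermediate
14 | C1 aldehyde with C9 pinacol boronate | O=CC[C@H](O[Si](C)(C)C(C)(C)C)[C@@]1(C)O[C@@H]1[C@@H](O[Si](CC)(CC)CC)[C@@H](C(C)C)CCB2OC(C)(C)C(C)(C)O2 | intermediate
15 | (Z)-vinyl iodide (I on C10 cis to C2) with C9 pinacol boronate | C/C(I)=C/C[C@H](O[Si](C)(C)C(C)(C)C)[C@@]1(C)O[C@@H]1[C@@H](O[Si](CC)(CC)CC)[C@@H](C(C)C)CCB2OC(C)(C)C(C)(C)O2 | intermediate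
16 | (Z)-alkenyllithium from 15 | C/C([Li])=C/C[C@H](O[Si](C)(C)C(C)(C)C)[C@@]1(C)O[C@@H]1[C@@H](O[Si](CC)(CC)CC)[C@@H](C(C)C)CCB2OC(C)(C)C(C)(C)O2 | intermediate
17 | eleven-membered cyclic lithium alkenyl boronate (B between C9 and C10, olefin cis in the ring) | [Li+].CC(C)(C)[Si](C)(C)O[C@H]1C/C=C(/C)[B-]3(OC(C)(C)C(C)(C)O3)CC[C@H](C(C)C)[C@H](O[Si](CC)(CC)CC)[C@H]2O[C@]12C | intermediate
18 | ten-membered 1-iodo-10-(pinacolboryl) carbocycle (drawn for one olefin face; the C1/C10 relation is fixed by anti addition) | CC(C)(C)[Si](C)(C)O[C@H]1C[C@@H](I)[C@@](C)(B3OC(C)(C)C(C)(C)O3)CC[C@H](C(C)C)[C@H](O[Si](CC)(CC)CC)[C@H]2O[C@]12C | intermediate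
19 | (1(10)E)-3-(TBS-oxy)-6-(TES-oxy)-4,5-epoxygermacr-1(10)-ene | CC(C)(C)[Si](C)(C)O[C@H]1C/C=C(\C)CC[C@H](C(C)C)[C@H](O[Si](CC)(CC)CC)[C@H]2O[C@]12C | intermediate
20 | (1(10)E)-3-(TBS-oxy)-4,5-epoxygermacr-1(10)-en-6-ol | CC(C)(C)[Si](C)(C)O[C@H]1C/C=C(\C)CC[C@H](C(C)C)[C@H](O)[C@H]2O[C@]12C | intermediate
21 | (1(10)E)-6-acetoxy-3-(TBS-oxy)-4,5-epoxygermacr-1(10)-ene | CC(C)(C)[Si](C)(C)O[C@H]1C/C=C(\C)CC[C@H](C(C)C)[C@H](OC(C)=O)[C@H]2O[C@]12C | intermediate
22 | (1(10)E)-6-acetoxy-4,5-epoxygermacr-1(10)-en-3-ol | O[C@H]1C/C=C(\C)CC[C@H](C(C)C)[C@H](OC(C)=O)[C@H]2O[C@]12C | intermediate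
23 | angelic acid, (Z)-2-methylbut-2-enoic acid | C/C=C(/C)C(=O)O | starting material
24 | angelic 2,4,6-trichlorobenzoic mixed anhydride | C/C=C(/C)C(=O)OC(=O)c1c(Cl)cc(Cl)cc1Cl | intermediate
25 | CNP0180504.1 | C/C=C(/C)C(=O)O[C@H]1C/C=C(\C)CC[C@H](C(C)C)[C@H](OC(C)=O)[C@H]2O[C@]12C | target

Total step count: 17. Longest linear sequence: 16 (steps 1–5 and 7–17).

Steps most likely to fail

1. Step 13. The alkenyllithium may attack the boronate of a second molecule and oligomerise before the eleven-membered ring closes. It may also be protonated, or t-BuLi may add to boron. The fallback uses known chemistry. It sets out from aldehyde 14 and comes back at 19. It gives up the boron extrusion and makes C9–C10 by direct sp3–sp2 coupling. Ohira–Bestmann homologation gives the terminal alkyne F1. LDA followed by MeI gives the methyl alkyne F2. Hydrozirconation with the Schwartz reagent (zirconium next to the methyl group, syn addition) followed by iodinolysis gives the (E)-vinyl iodide F3. An intramolecular Suzuki–Miyaura coupling under syringe-pump dilution (Pd(dppf)Cl2, AsPh3, Cs2CO3, DMF/THF/H2O) then closes the ring with retention of the E geometry.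

2. Step 12. The ylide may give poor Z/E control, may lose iodine before olefination, or may act as a base and eliminate the β-silyloxy group of the aldehyde. The fallback sets out from 14 and comes back at the alkenyllithium 16. Ramirez dibromo-olefination (CBr4, PPh3, Et3N) gives the 1,1-dibromoalkene F4. A trans-selective Negishi methylation (MeZnCl, Pd/DPEphos) replaces only the bromine trans to C2 and gives the (Z)-vinyl bromide F5. Bromine–lithium exchange with t-BuLi under the conditions of step 13 then produces 16.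

3. Step 17. Acylation of the C3 carbinol next to quaternary C4 may be slow, and the forcing conditions may isomerise the angelate to the tiglate. The fallback sets out from 22 and comes back at 25, and it builds the Z olefin on the ester instead of transferring it. Steglich esterification with 2-[bis(2,2,2-trifluoroethoxy)phosphoryl]propanoic acid gives the phosphonopropionate F6. A Still–Gennari olefination with acetaldehyde (KHMDS, 18-crown-6, THF, −78 °C) then gives the angelate.

Further compounds
F1 | step 13 | terminal alkyne (C10≡C1) with C9 pinacol boronate | C#CC[C@H](O[Si](C)(C)C(C)(C)C)[C@@]1(C)O[C@@H]1[C@@H](O[Si](CC)(CC)CC)[C@@H](C(C)C)CCB2OC(C)(C)C(C)(C)O2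
F2 | step 13 | methyl alkyne (C14–C10≡C1) with C9 pinacol boronate | CC#CC[C@H](O[Si](C)(C)C(C)(C)C)[C@@]1(C)O[C@@H]1[C@@H](O[Si](CC)(CC)CC)[C@@H](C(C)C)CCB2OC(C)(C)C(C)(C)O2
F3 | step 13 | (E)-vinyl iodide (I on C10 trans to C2) with C9 pinacol boronate | C/C(I)=C\C[C@H](O[Si](C)(C)C(C)(C)C)[C@@]1(C)O[C@@H]1[C@@H](O[Si](CC)(CC)CC)[C@@H](C(C)C)CCB2OC(C)(C)C(C)(C)O2
F4 | step 12 | 1,1-dibromoalkene from 14 | BrC(Br)=CC[C@H](O[Si](C)(C)C(C)(C)C)[C@@]1(C)O[C@@H]1[C@@H](O[Si](CC)(CC)CC)[C@@H](C(C)C)CCB2OC(C)(C)C(C)(C)O2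
F5 | step 12 | (Z)-vinyl bromide (Br on C10 cis to C2) with C9 pinacol boronate | C/C(Br)=C/C[C@H](O[Si](C)(C)C(C)(C)C)[C@@]1(C)O[C@@H]1[C@@H](O[Si](CC)(CC)CC)[C@@H](C(C)C)CCB2OC(C)(C)C(C)(C)O2
F6 | step 17 | 3-O-{2-[bis(2,2,2-trifluoroethoxy)phosphoryl]propanoyl} derivative of 22 (epimers at the P-bearing carbon) | CC(C(=O)O[C@H]1C/C=C(\C)CC[C@H](C(C)C)[C@H](OC(C)=O)[C@H]2O[C@]12C)P(=O)(OCC(F)(F)F)OCC(F)(F)F
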